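## Retrosynthetic overview

1. The last bond is the C11–O aryl ether, made by Mitsunobu coupling of the 11-hydroxy drimenone with isofraxidin; just before that, C5 (α to the C6 ketone) is epimerised from the cis- to the trans-decalin.
2. Ring B is made by inserting propyne (C7, C8 and the C8 methyl) into the C6–C9 bond of a cis-fused cyclobutanone with a zerovalent nickel catalyst, a strain-driven [4+2] ring expansion that forms C6–C7 and C8–C9 together.
3. The enabling feature is that the C6 carbonyl of ring B is flanked by C5 and C9, which are both bonded to the quaternary C10. The unit C6–C5–C10–C9 can therefore be folded into a four-membered ketone on ring A, and the rest of ring B, C7=C8(CH3), is simply propyne.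
4. Ring A and the cyclobutanone are closed together by one intramolecular keteniminium–alkene [2+2] cycloaddition of an open-chain amide onto a (Z)-trisubstituted (neryl) alkene, which sets C5, C9 and C10.
5. The open chain comes from nerol: terminal-alkene cleavage, iridium-catalysed asymmetric reverse prenylation (C3 stereocentre, C4 gem-dimethyl, C5–C6), isovalerate, hydroboration/oxidation. Ring order: ring A with the four-membered ring, then ring B, coumarin last.

Key step: step 10

Numbering convention: drimane numbering is used for all intermediates (ring A = C1–C5, C10; ring B = C5–C10; C11 = CH2O on C9; C12 = CH3 on C8); β is the face of the C10 methyl. The target has 10β-CH3, 5α-H, 9β-H (C11 α), 3α-O-acyl, with C3 of R configuration.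

Assumption: (R)-SEGPHOS is taken as the ligand antipode that gives the R carbinol in step 4, and the (2R,5R) antipode of 2,5-dimethylpyrrolidine as the auxiliary that directs the cycloaddition of step 9 to the required face; if either sense proves opposite, the other antipode is used with no other change.

## Route

Step 1
Reactants: 1 nerol, (2Z)-3,7-dimethylocta-2,6-dien-1-ol
Product: 2 neryl tert-butyldiphenylsilyl ether
Conditions: TBDPSCl, imidazole, DMF, 0 °C → rt
Reagents that add atoms: tert-butyldiphenylsilyl chloride, CC(C)(C)[Si](Cl)(c1ccccc1)c1ccccc1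
Why: Imidazole-promoted silylation of a primary allylic alcohol gives a robust silyl ether that leaves the Z alkene untouched.

Step 2
Reactants: 2 neryl tert-butyldiphenylsilyl ether
Product: 3 6,7-epoxide of 2 (racemic at the epoxide CH)
Conditions: mCPBA (1.05 equiv), NaHCO3, CH2Cl2, −20 → 0 °C
Reagents that add atoms: 3-chloroperoxybenzoic acid, OOC(=O)c1cccc(Cl)c1
Why: Prilezhaev epoxidation should be fastest at the remote, more electron-rich trisubstituted alkene because the other alkene is deactivated by its allylic oxygen; the new centre is racemic and is destroyed in step 3.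

Step 3
Reactants: 3 6,7-epoxide of 2
Product: 4 (4Z)-6-[(tert-butyldiphenylsilyl)oxy]-4-methylhex-4-enal
Conditions: HIO4·2H2O, THF/H2O, 0 °C
Reagents that add atoms: none
Why: Periodic acid hydrolyses the epoxide and cleaves the resulting diol (Malaprade cleavage), the classical degradation of terpenoid terminal epoxides to the aldehyde, with loss of acetone.

Step 4
Reactants: 4 (4Z)-6-[(tert-butyldiphenylsilyl)oxy]-4-methylhex-4-enal; 5 3-methylbuta-1,2-diene
Product: 6 (4R,7Z)-9-[(tert-butyldiphenylsilyl)oxy]-3,3,7-trimethylnona-1,7-dien-4-ol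
Conditions: [Ir(cod)Cl]2 (2.5 mol %), (R)-SEGPHOS (5 mol %), 4-cyano-3-nitrobenzoic acid (10 mol %), Cs2CO3 (20 mol %), iPrOH (2 equiv), toluene, 50 °C
Reagents that add atoms: none
Why: In this iridium-catalysed transfer-hydrogenative reverse prenylation the 1,1-dimethylallyl–iridium species formed by hydrometalation of the allene adds to the aldehyde at its substituted terminus through a closed chair transition state, and the C3 stereocentre is set by the chiral iridium–SEGPHOS catalyst (catalyst control).

Step 5
Reactants: 6 (4R,7Z)-9-[(tert-butyldiphenylsilyl)oxy]-3,3,7-trimethylnona-1,7-dien-4-ol; 7 3-methylbutanoic anhydride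
Product: 8 (4R,7Z)-9-[(tert-butyldiphenylsilyl)oxy]-3,3,7-trimethylnona-1,7-dien-4-yl 3-methylbutanoate
Conditions: DMAP (0.2 equiv), Et3N, CH2Cl2, rt → 40 °C
Reagents that add atoms: none
Why: DMAP-catalysed acyl transfer acylates the hindered secondary alcohol and installs the isovalerate of the target, which also protects O3 for the rest of the route.

Step 6
Reactants: 8 (4R,7Z)-9-[(tert-butyldiphenylsilyl)oxy]-3,3,7-trimethylnona-1,7-dien-4-yl 3-methylbutanoate
Product: 10 (4R,7Z)-9-[(tert-butyldiphenylsilyl)oxy]-1-hydroxy-3,3,7-trimethylnon-7-en-4-yl 3-methylbutanoate, via B-alkyl-9-BBN adduct 9 (not isolated)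
Conditions: 9-BBN, THF, 0 °C → rt; then 30% H2O2, aq NaOAc, 0 °C → rt
Reagents that add atoms: hydrogen peroxide, OO (hydroxyl oxygen); 9-borabicyclo[3.3.1]nonane, C1CC2CCCC(C1)B2 (carried by intermediate 9 only)
Why: Hydroboration–oxidation with the bulky borane should take the monosubstituted vinyl group anti-Markovnikov in preference to the trisubstituted alkene, and the buffered peroxide oxidation spares the ester.

Step 7
Reactants: 10 (4R,7Z)-9-[(tert-butyldiphenylsilyl)oxy]-1-hydroxy-3,3,7-trimethylnon-7-en-4-yl 3-methylbutanoate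
Product: 12 (4R,7Z)-9-[(tert-butyldiphenylsilyl)oxy]-3,3,7-trimethyl-4-[(3-methylbutanoyl)oxy]non-7-enoic acid, via 1-oxo aldehyde 11 (not isolated)
Conditions: TEMPO (20 mol %), PhI(OAc)2 (2.5 equiv), MeCN/H2O, rt
Reagents that add atoms: water, O (second oxygen of the carboxyl group)
Why: The oxoammonium-mediated oxidation takes the primary alcohol through the aldehyde hydrate to the acid without touching the alkene, the ester or the silyl ether.

Step 8
Reactants: 12 (4R,7Z)-9-[(tert-butyldiphenylsilyl)oxy]-3,3,7-trimethyl-4-[(3-methylbutanoyl)oxy]non-7-enoic acid; 13 (2R,5R)-2,5-dimethylpyrrolidine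
Product: 15 (2R,5R)-2,5-dimethylpyrrolidine amide of 12, via acid chloride 14 (not isolated)
Conditions: (COCl)2, cat. DMF, CH2Cl2, 0 °C → rt; then 13, Et3N, CH2Cl2, 0 °C → rt
Reagents that add atoms: oxalyl chloride, O=C(Cl)C(Cl)=O (its chlorine is carried by intermediate 14 only)
Why: Acid chloride formation followed by Schotten–Baumann-type amidation attaches the C2-symmetric amine, which later gives a keteniminium ion free of E/Z isomers.

Step 9
Reactants: 15 (2R,5R)-2,5-dimethylpyrrolidine amide of 12
Product: 18 cis-fused cyclobutanone (ring A fused at C5–C10 to the four-membered ketone C5–C6(=O)–C9–C10; 10β-CH3, 5β-H, 9β-H, CH2OTBDPS α, 3α-O-isovaleroyl), via keteniminium triflate 16 (not isolated), via cyclobutaniminium triflate 17 (not isolated)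
Conditions: Tf2O, 2,4,6-collidine, ClCH2CH2Cl, −20 → 80 °C; then aq NaHCO3, 40 °C
Reagents that add atoms: water, O (ketone oxygen of 18); trifluoromethanesulfonic anhydride, O=S(=O)(OS(=O)(=O)C(F)(F)F)C(F)(F)F (triflate counter-ion of 16 and 17 only)
Why: In this intramolecular keteniminium–alkene [2+2] cycloaddition the electrophilic C6 bonds to the less substituted alkene carbon C9 and C5 to the cation-stabilising C10, so ring A and the cyclobutane close together; the Z geometry is transferred suprafacially (C11 cis to C1, trans to the C10 methyl), the cis fusion is enforced by the four-membered ring, and the face relative to C3 is set by the C2-symmetric pyrrolidinium auxiliary, which is lost on hydrolysis.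

Step 10
Reactants: 18 cis-fused cyclobutanone; 19 propyne
Product: 20 cis-fused enone, 11-[(tert-butyldiphenylsilyl)oxy]-6-oxo-5β,9β(H)-drim-7-en-3α-yl 3-methylbutanoate
Conditions: Ni(cod)2 (10 mol %), PCy3 (20 mol %), propyne (3 equiv, slow addition), toluene, 100 °C, sealed vessel
Reagents that add atoms: none
Why: Proposed new method: oxidative cyclisation of the strained C6 carbonyl and propyne on zerovalent nickel should give an oxanickelacyclopentene in which the unsubstituted alkyne carbon C7 is bonded to the crowded C6 and the methyl-bearing C8 to nickel; β-carbon elimination then cleaves the C6–C9 bond with release of the four-membered-ring strain, and C(sp2)–C(sp3) reductive elimination from the seven-membered nickelacycle forms C8–C9 and returns the catalyst. The closest known reaction type is the Ni(cod)2/phosphine-catalysed intermolecular insertion of internal alkynes into 3-substituted cyclobutanones and azetidin-3-ones; the use of a terminal alkyne and of an α,α'-disubstituted ring-fused cyclobutanone is the untested part. Ring B is closed as a formal [4+2] ring expansion in which C9–C10–C5–C6 supplies four atoms and propyne two. No stereocentre is created: C9 is carried over with retention in both the β-carbon elimination and the reductive elimination, and C5 and C10 are untouched, so 20 keeps the cis fusion of 18. Three selectivities are needed: cleavage of C6–C9 rather than C6–C5, secured because C5 lies between the quaternary C4 and C10 and cannot easily reach nickel; the alkyne orientation, secured by the steric difference between H and CH3 in the oxidative cyclisation; and cross-reaction over alkyne oligomerisation, addressed by slow addition of propyne. The silyl ether on C11 was chosen because a silyloxide is a poor leaving group for β-oxygen elimination from the C9–nickel intermediate.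

Step 11
Reactants: 20 cis-fused enone
Product: 21 trans-fused enone, 11-[(tert-butyldiphenylsilyl)oxy]-6-oxo-9β(H)-drim-7-en-3α-yl 3-methylbutanoate (5α-H)
Conditions: DBU (0.3 equiv), toluene, 40 °C
Reagents that add atoms: none
Why: Base-mediated epimerisation through the C5 enolate should favour the trans-decalin, because the cis isomer must place either C4 or C6 syn-diaxial to another substituent (C11 or the axial 3α-acyloxy group), while H9 is pseudo-equatorial in the product and poorly aligned with the enone, which should protect C9.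

Step 12
Reactants: 21 trans-fused enone
Product: 22 11-hydroxy-6-oxo-9β(H)-drim-7-en-3α-yl 3-methylbutanoate
Conditions: HF·pyridine, pyridine/THF, 0 °C → rt
Reagents that add atoms: none
Why: Fluoride-mediated desilylation under buffered acidic conditions avoids a free alkoxide, so neither vinylogous retro-aldol cleavage nor acyl migration is expected.

Step 13
Reactants: 22 11-hydroxy-6-oxo-9β(H)-drim-7-en-3α-yl 3-methylbutanoate; 23 isofraxidin (7-hydroxy-6,8-dimethoxycoumarin)
Product: 24 target, 7-{[3α-(3-methylbutanoyloxy)-6-oxo-9β(H)-drim-7-en-11-yl]oxy}-6,8-dimethoxycoumarin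
Conditions: PPh3, DIAD, THF, 0 → 50 °C
Reagents that add atoms: none
Why: Mitsunobu etherification joins the primary alcohol to the acidic phenol by SN2 displacement at C11; no stereocentre is involved, and the weakly basic medium together with the pseudo-equatorial H9 should suppress vinylogous β-elimination.

## Compound list

1 | nerol, (2Z)-3,7-dimethylocta-2,6-dien-1-ol | CC(C)=CCC/C(C)=C\CO | starting material
2 | neryl tert-butyldiphenylsilyl ether | CC(C)=CCC/C(C)=C\CO[Si](c1ccccc1)(c1ccccc1)C(C)(C)C | intermediate
3 | tert-butyl{[(2Z)-5-(3,3-dimethyloxiran-2-yl)-3-methylpent-2-en-1-yl]oxy}diphenylsilane (racemic at the epoxide CH) | CC1(C)OC1CC/C(C)=C\CO[Si](c1ccccc1)(c1ccccc1)C(C)(C)C | intermediate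
4 | (4Z)-6-[(tert-butyldiphenylsilyl)oxy]-4-methylhex-4-enal | O=CCC/C(C)=C\CO[Si](c1ccccc1)(c1ccccc1)C(C)(C)C | intermediate
5 | 3-methylbuta-1,2-diene | CC(C)=C=C | starting material
6 | (4R,7Z)-9-[(tert-butyldiphenylsilyl)oxy]-3,3,7-trimethylnona-1,7-dien-4-ol | C=CC(C)(C)[C@H](O)CC/C(C)=C\CO[Si](c1ccccc1)(c1ccccc1)C(C)(C)C | intermediate
7 | 3-methylbutanoic anhydride | CC(C)CC(=O)OC(=O)CC(C)C | starting material
8 | (4R,7Z)-9-[(tert-butyldiphenylsilyl)oxy]-3,3,7-trimethylnona-1,7-dien-4-yl 3-methylbutanoate | C=CC(C)(C)[C@H](OC(=O)CC(C)C)CC/C(C)=C\CO[Si](c1ccccc1)(c1ccccc1)C(C)(C)C | intermediate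
9 | B-alkyl-9-borabicyclo[3.3.1]nonane adduct of 8 (boron on the terminal carbon) | C1CC2CCCC(C1)B2CCC(C)(C)[C@H](OC(=O)CC(C)C)CC/C(C)=C\CO[Si](c1ccccc1)(c1ccccc1)C(C)(C)C | intermediate
10 | (4R,7Z)-9-[(tert-butyldiphenylsilyl)oxy]-1-hydroxy-3,3,7-trimethylnon-7-en-4-yl 3-methylbutanoate | OCCC(C)(C)[C@H](OC(=O)CC(C)C)CC/C(C)=C\CO[Si](c1ccccc1)(c1ccccc1)C(C)(C)C | intermediate
11 | (4R,7Z)-9-[(tert-butyldiphenylsilyl)oxy]-3,3,7-trimethyl-1-oxonon-7-en-4-yl 3-methylbutanoate | O=CCC(C)(C)[C@H](OC(=O)CC(C)C)CC/C(C)=C\CO[Si](c1ccccc1)(c1ccccc1)C(C)(C)C | intermediate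
12 | (4R,7Z)-9-[(tert-butyldiphenylsilyl)oxy]-3,3,7-trimethyl-4-[(3-methylbutanoyl)oxy]non-7-enoic acid | OC(=O)CC(C)(C)[C@H](OC(=O)CC(C)C)CC/C(C)=C\CO[Si](c1ccccc1)(c1ccccc1)C(C)(C)C | intermediate
13 | (2R,5R)-2,5-dimethylpyrrolidine | C[C@@H]1CC[C@@H](C)N1 | starting material
14 | acid chloride of 12 | ClC(=O)CC(C)(C)[C@H](OC(=O)CC(C)C)CC/C(C)=C\CO[Si](c1ccccc1)(c1ccccc1)C(C)(C)C | intermediate
15 | (4R,7Z)-9-[(tert-butyldiphenylsilyl)oxy]-1-[(2R,5R)-2,5-dimethylpyrrolidin-1-yl]-3,3,7-trimethyl-1-oxonon-7-en-4-yl 3-methylbutanoate | C[C@@H]1CC[C@@H](C)N1C(=O)CC(C)(C)[C@H](OC(=O)CC(C)C)CC/C(C)=C\CO[Si](c1ccccc1)(c1ccccc1)C(C)(C)C | intermediate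
16 | keteniminium triflate from 15 (N=C6=C5) | C[C@@H]1CC[C@@H](C)[N+]1=C=CC(C)(C)[C@H](OC(=O)CC(C)C)CC/C(C)=C\CO[Si](c1ccccc1)(c1ccccc1)C(C)(C)C.[O-]S(=O)(=O)C(F)(F)F | intermediate
17 | cyclobutaniminium triflate (iminium at C6 of the cis-fused bicycle) | CC(C)(C)[Si](c1ccccc1)(c1ccccc1)OC[C@@H]1C(=[N+]3[C@H](C)CC[C@H]3C)[C@@H]2C(C)(C)[C@H](OC(=O)CC(C)C)CC[C@]12C.[O-]S(=O)(=O)C(F)(F)F | intermediate
18 | cis-fused cyclobutanone: ring A fused at C5–C10 to C5–C6(=O)–C9–C10; 10β-CH3, 5β-H, 9β-H, 9α-CH2OTBDPS, 3α-O-isovaleroyl | CC(C)(C)[Si](c1ccccc1)(c1ccccc1)OC[C@@H]1C(=O)[C@@H]2C(C)(C)[C@H](OC(=O)CC(C)C)CC[C@]12C | intermediate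
19 | propyne | CC#C | starting material
20 | 11-[(tert-butyldiphenylsilyl)oxy]-6-oxo-5β,9β(H)-drim-7-en-3α-yl 3-methylbutanoate (cis-decalin) | CC(C)(C)[Si](c1ccccc1)(c1ccccc1)OC[C@@H]1C(C)=CC(=O)[C@@H]2C(C)(C)[C@H](OC(=O)CC(C)C)CC[C@]12C | intermediate
21 | 11-[(tert-butyldiphenylsilyl)oxy]-6-oxo-9β(H)-drim-7-en-3α-yl 3-methylbutanoate (5α-H, trans-decalin) | CC(C)(C)[Si](c1ccccc1)(c1ccccc1)OC[C@@H]1C(C)=CC(=O)[C@H]2C(C)(C)[C@H](OC(=O)CC(C)C)CC[C@]12C | intermediate
22 | 11-hydroxy-6-oxo-9β(H)-drim-7-en-3α-yl 3-methylbutanoate | OC[C@@H]1C(C)=CC(=O)[C@H]2C(C)(C)[C@H](OC(=O)CC(C)C)CC[C@]12C | intermediate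
23 | isofraxidin, 7-hydroxy-6,8-dimethoxycoumarin | COc1cc2ccc(=O)oc2c(OC)c1O | starting material
24 | 7-{[3α-(3-methylbutanoyloxy)-6-oxo-9β(H)-drim-7-en-11-yl]oxy}-6,8-dimethoxycoumarin | COc1cc2ccc(=O)oc2c(OC)c1OC[C@@H]1C(C)=CC(=O)[C@H]2C(C)(C)[C@H](OC(=O)CC(C)C)CC[C@]12C | target

## Step count and risks

Total steps: 13. Longest linear sequence: 13 steps, from nerol 1.

Steps most likely to fail:

1. Step 10 (the proposed new method). The catalyst may be consumed by oligomerisation of the terminal alkyne, nickel may insert into C6–C5 instead of C6–C9, or β-oxygen elimination may occur from the C9–nickel intermediate. The fallback makes the two bonds in separate, known steps and sets out from 18. Addition of HC≡CMgBr in the presence of CeCl3 (THF, −78 °C) to the C6 carbonyl should give the 6-ethynylcyclobutanol F1 (mixture at C6, of no consequence). Crabbé homologation (CuBr, paraformaldehyde, iPr2NH, dioxane, reflux) should convert it into the 6-allenylcyclobutanol F2. Treatment with [Rh(OH)(cod)]2 and rac-BINAP in toluene at 90 °C then follows the known rhodium-catalysed ring expansion of 1-allenylcyclobutanols to 3-methylcyclohex-2-enones: the monovalent rhodium alkoxide undergoes β-carbon elimination, the C9–rhodium bond adds to the central allene carbon C8, and protonation at the allene terminus gives the C12 methyl. The fallback comes back to the route at 20.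

2. Step 9. The strongly electrophilic activation may ionise the allylic silyl ether, or the facial discrimination of the cycloaddition may be poor. The fallback sets out from 12 and uses the neutral ketene instead. The acid chloride 14 is made as in step 8 and heated with iPr2NEt in toluene at reflux under high dilution, so that the ketene F3 forms and undergoes the thermal intramolecular ketene–alkene [2+2] cycloaddition with the same regiochemistry and the same transfer of the Z geometry. The face is then under substrate control only, and the diastereomers would be separated by chromatography. The fallback comes back to the route at 18.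

3. Step 13. Displacement at the β-branched C11 by the di-ortho-substituted phenol may be slow, so that the Mitsunobu betaine is consumed unproductively. The fallback sets out from 22. Tf2O and 2,6-lutidine in CH2Cl2 at −78 °C should give the primary triflate F4, which is treated with 23 and Cs2CO3 in MeCN at 0 °C → rt (Williamson-type alkylation of the weakly basic phenoxide by an isolated, highly reactive sulfonate). The fallback comes back to the route at 24.

## Further compounds

F1 | step 10 | 6-ethynyl-6-hydroxy derivative of 18 (1-ethynylcyclobutanol, mixture at C6) | CC(C)(C)[Si](c1ccccc1)(c1ccccc1)OC[C@@H]1C(O)(C#C)[C@@H]2C(C)(C)[C@H](OC(=O)CC(C)C)CC[C@]12C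
F2 | step 10 | 6-hydroxy-6-(propa-1,2-dienyl) derivative of 18 (1-allenylcyclobutanol, mixture at C6) | CC(C)(C)[Si](c1ccccc1)(c1ccccc1)OC[C@@H]1C(O)(C=C=C)[C@@H]2C(C)(C)[C@H](OC(=O)CC(C)C)CC[C@]12C
F3 | step 9 | ketene from 14 (O=C6=C5H) | O=C=CC(C)(C)[C@H](OC(=O)CC(C)C)CC/C(C)=C\CO[Si](c1ccccc1)(c1ccccc1)C(C)(C)C
F4 | step 13 | C11 trifluoromethanesulfonate of 22 | O=S(=O)(OC[C@@H]1C(C)=CC(=O)[C@H]2C(C)(C)[C@H](OC(=O)CC(C)C)CC[C@]12C)C(F)(F)F
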